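## Structural features

The target is a 3-O-methylflavonol. Ring A (benzo) is fused to the 4-pyranone ring C, C2 carries ring B (4-hydroxy-3-methoxyphenyl), and C8 carries, through a CH2 bridge, a fourth ring D (2-hydroxyphenyl). Ring A is substituted at every position except C6: O1 at C8a, the benzyl branch at C8, a methoxy group at C7, a free carbonyl-chelated hydroxyl at C5, and C4 at C4a. The target has no stereocentre; the route creates three contiguous ones (C2, C3, C4 of a flavan-3,4-diol) and erases them all.

Six oxygens must be told apart: O3, O7 and O3′ stay methylated, while O5, O4′ and O2″ end as free phenols, and O5 and O7 sit meta to each other on the same ring. A precursor with methyl on both O5 and O7 would force a late mono-demethylation at O5 beside the equally carbonyl-flanked O3 methyl ether. The plan therefore carries O5 as a benzyl ether from the first step.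

Fragile points are the doubly benzylic CH2 bridge, the very electron-rich ring A (easy benzylic cations at C4 and at the bridge), and an enolisable α-aryloxy-α-aryl aldehyde among the intermediates. The real difficulty is the regiochemistry of hexasubstituted ring A together with a 3-oxygenated pyranone. The key step uses the fact that C3 and C4 of ring C are bonded to each other and both carry oxygen, so the C3–C4 bond can come from the reductive union of two aldehyde carbons.

## Logic of the disconnections

20 to 19: the three benzyl–oxygen bonds at O5, O4′ and O2″ are cut. One protecting group for all three future phenols allows a neutral hydrogenolysis that cannot touch the three methyl ethers. The demand is that O5 and O7 are differentiated at the very start and that the chromone C2=C3 bond and the diarylmethane survive H2.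

19 to 18: the O3–CH3 bond is cut. In 18 the enolic O3–H is the only acidic hydroxyl, so no selectivity problem arises. The demand is O- rather than C-alkylation.

18 to 15: no skeletal bond is cut; C3 and C4 are lowered from the dione/enol level to two carbinols. This exposes a 1,2-diol, the retron of a pinacol coupling, and turns an aromatic pyranone problem into a saturated ring closure. The demand is an oxidant that takes both secondary alcohols to carbonyls without cleaving C3–C4; the hydrogen on C2 then allows tautomerisation, so the configuration of 15 does not matter.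

15 to 14: the C3–C4 bond is cut, and each carbon becomes an aldehyde. Ring C opens to an aryl ether that links two aldehydes, so the skeleton falls into a ring A hydroxy aldehyde and a two-carbon piece carrying ring B. The demand is a reductive polarity reversal in which the ketyl forms at the ring A aldehyde and the ring closes before the ring A aryloxide can be expelled from the neighbouring carbon.

14 to 13 to 12: only oxidation levels change (two aldehydes, two primary alcohols, aldehyde plus ester). The α-aryloxy-α-aryl aldehyde is too labile to carry, whereas an ester is the stable form in which to make the O1–C2 bond. The demand is exhaustive hydride reduction, then a non-basic double oxidation, with 14 used at once.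

12 to 7 and 11: the O1–C2 ether bond is cut. This is the convergent cut between the ring A/D half and the ring B half, and the electrophilic carbon is activated by both ester and aryl group. The demand is an SN2 reaction of a hindered, chelated phenoxide without a following aldol onto the ortho aldehyde.

11 to 9 to 8: the C2–Br bond, then the two benzyl–oxygen bonds (ether and ester), are cut. This traces C2, C3 and ring B to an arylacetic acid that already has the right oxygen pattern. The demand is an ionic α-bromination that leaves benzylic ether CH2 groups alone.

7 to 6: the C4–C4a bond is cut (loss of the formyl carbon). C4 enters as a one-carbon unit at the only free position ortho to the phenol. The demand is strictly ortho-selective formylation.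

6 to 5 to 2 and 3 (through 4): the CH2 bridge is first traced back to a carbinol, then the bond between the bridge carbon and ring D is cut. The bridge carbon is the formyl carbon of 2, so the place of the benzyl branch on ring A is fixed by the starting aldehyde and not by a Friedel–Crafts preference. The demand is an aryl Grignard addition that tolerates the free phenol (one sacrificial equivalent) and a deoxygenation that spares the benzyl ethers.

2 to 1: the benzyl–oxygen bond at the future O5 is cut. The hydrogen bond of the ortho hydroxyl to the aldehyde differentiates the two ring A hydroxyls at the outset. The demand is clean mono-alkylation.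

## Other disconnections considered

Alternative 1: The cut runs through O1–C8a and C4a–C5, so neither ring C nor ring A exists in the precursor. That precursor is an open polycarbonyl chain (ketone carbons C2, C4 and C8a, a methyl enol ether at C7, a terminal ester at C5) already carrying ring B, the O3 methyl group and the ring D benzyl branch.
- Forward key step: strong acid would first cyclodehydrate the 1,3,5-tricarbonyl array to the 4-pyranone. A dehydrating superacid medium would then drive C4a onto the ester carbon, and the new ring would aromatise to 5-hydroxy-2-(4-isopropoxy-3-methoxyphenyl)-8-(2-isopropoxybenzyl)-3,7-dimethoxychromen-4-one A1.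
- In its favour: two rings form in one operation, with no stereocentre made and destroyed and no redox adjustment. It is better than the chosen plan on two points: O5 emerges as the free phenol while O7 is already methylated, so no separate differentiation step is needed, and A1 is one deprotection from the target against three steps from 15.
- Against it here: the chain needs several Claisen-type acylations around an acid-labile enol ether and an easily enolised α-methoxy-1,3-diketone, probably more steps than steps 1 to 9. The fold has competitors (the C6 methylene can condense with the C8a ketone before the pyranone exists). The forcing medium for acylation at C4a can dealkylate aryl isopropyl ethers and acylate rings B and D.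
- Comparison: structurally A1 is closer to the target than 15. Mechanistically it is a cascade whose order is set only by relative rates, whereas step 10 forms one bond between two defined carbons. It is ahead in steps after the key step and probably behind in the number and reliability of the steps before it.

Alternative 2: The cut removes ring A (C5–C6, C7–C8 and C4a–C5) from a preformed 2-aryl-3-methoxy-4-pyranone whose C8a bears an α-diazo ketone side chain with the ring D benzyl unit. The two-carbon partner is methoxyacetylene A3.
- Forward key step: photochemical Wolff rearrangement would give a vinylketene, with the C4a=C8a bond of the pyranone as the vinyl part. Addition of A3 in a [2+2] sense, 4π opening of the cyclobutenone, 6π closure and tautomerisation (Danheiser benzannulation) would give 2-(4-benzyloxy-3-methoxyphenyl)-8-(2-benzyloxybenzyl)-5-hydroxy-3,7-dimethoxychromen-4-one A2.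
- In its favour: the mechanism dictates the ring A pattern (the ketene carbon becomes C5–OH, the oxygenated alkyne carbon becomes C7). It is better than the chosen plan in delivering the free 5-hydroxyl directly and in needing only one hydrogenolysis after the key step.
- Against it here: the pyranone diazo ketone is far from catalogue compounds. 4-Pyranones have their own photochemistry at the wavelengths of the Wolff rearrangement. A carbene next to a benzylic CH2 can undergo 1,2-hydrogen shift. A3 is volatile and labile and must be made and used in excess.
- Comparison: equal in convergence; better in protecting-group and redox economy; worse in availability of the precursor and in the practicality of a photochemical step with a sensitive alkyne. The chosen plan builds ring A by classical, regiochemically unambiguous steps.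

Alternative 3: The cut is C4–C4a. Ring A is then a plain aryl ether (an analogue of 6 without the formyl carbon) bound through O1 to C2 of an (E)-configured 3-aryl-2-methoxyacrylic acid, which holds C2, C3, C4 and the O3 methyl group.
- Forward key step: activation of the acid as a mixed perfluoroacyl anhydride would give an acylating species that attacks the only free position ortho to O1 (intramolecular Friedel–Crafts acylation). This closes the pyranone as 2-(4-benzyloxy-3-methoxyphenyl)-8-(2-benzyloxybenzyl)-3,5,7-trimethoxychromen-4-one A4.
- In its favour: two-electron chemistry on the most nucleophilic arene of the molecule and no stereocentres. It is better than the chosen plan in redox and step economy after ring closure, because the oxidation level and the O3 methyl group are correct at once (no diol, no oxidation, no methylation). It is equal in the ring A/D chemistry it needs.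
- Against it here: the acid has a tetrasubstituted enol ether double bond of defined geometry, with the carboxyl cis to the aryloxy group, and is not simply made (conjugate addition of the phenol to an arylpropiolate leaves C3 without oxygen). The electron-rich enol ether can hydrolyse, or the acid decarboxylate, under acidic activation, and the benzyl ethers see strong acid. With methyl on O5, A4 still needs the chelation-controlled mono-demethylation beside the O3 methyl ether that the chosen plan avoids; a benzyl ether on O5 would repair this in either plan.
- Comparison: it is the shortest on paper and mechanistically the simplest, and would be preferred if the acrylic acid were at hand. The chosen plan trades three extra late steps for a precursor whose every bond is made by routine reactions.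

Key step: step 10

Remark on the chemistry: all chiral intermediates are racemic (one enantiomer drawn), and 1, 3 and 8 are assumed to be catalogue compounds (3 is otherwise one O-benzylation from 2-bromophenol).

Step 1
Reactants: 1 2,4-dihydroxy-6-methoxybenzaldehyde
Product: 2 4-(benzyloxy)-2-hydroxy-6-methoxybenzaldehyde
Conditions: BnBr (1.05 equiv), K2CO3 (1.1 equiv), acetone, 50 °C
Reagents that add atoms: benzyl bromide, BrCc1ccccc1
Why: Williamson ether synthesis; the 2-hydroxyl is tied up in a hydrogen bond to the aldehyde, so the free and more acidic 4-phenoxide (para to the aldehyde) should be alkylated selectively by one equivalent of halide.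

Step 2
Reactants: 2 4-(benzyloxy)-2-hydroxy-6-methoxybenzaldehyde; 3 benzyl 2-bromophenyl ether
Product: 5 5-(benzyloxy)-2-{[2-(benzyloxy)phenyl](hydroxy)methyl}-3-methoxyphenol (racemic), via 2-(benzyloxy)phenylmagnesium bromide 4 (not isolated)
Conditions: 3 (2.4 equiv), Mg, I2 (cat.), THF, 50 °C; then 2, THF, 0 °C to rt; aq NH4Cl
Reagents that add atoms: none
Why: Grignard addition; the first equivalent of 4 deprotonates the phenol and the second adds to the aldehyde of the magnesium phenoxide, giving a racemic carbinol whose stereocentre is removed in step 3.

Step 3
Reactants: 5 5-(benzyloxy)-2-{[2-(benzyloxy)phenyl](hydroxy)methyl}-3-methoxyphenol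
Product: 6 5-(benzyloxy)-2-[2-(benzyloxy)benzyl]-3-methoxyphenol
Conditions: Et3SiH (3 equiv), CF3CO2H (3 equiv), CH2Cl2, −20 to 0 °C
Reagents that add atoms: none
Why: Ionic hydrogenation; the carbinol ionises easily to a diarylmethyl cation stabilised by the ortho and para oxygens of ring A, and the silane delivers hydride to it; excess silane and dilution suppress Friedel–Crafts capture by a second ring A.

Step 4
Reactants: 6 5-(benzyloxy)-2-[2-(benzyloxy)benzyl]-3-methoxyphenol
Product: 7 6-(benzyloxy)-3-[2-(benzyloxy)benzyl]-2-hydroxy-4-methoxybenzaldehyde
Conditions: MgCl2 (2 equiv), Et3N (4 equiv), (CH2O)n (6 equiv), MeCN, 80 °C; aq HCl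
Reagents that add atoms: paraformaldehyde (as formaldehyde), C=O
Why: Casnati–Skattebøl ortho-formylation; the magnesium phenoxide delivers formaldehyde within a chelate to the only free ortho position, and a second formaldehyde oxidises the resulting benzylic alkoxide by hydride transfer, so the free para position is not attacked.

Step 5
Reactants: 8 homovanillic acid
Product: 9 benzyl 2-[4-(benzyloxy)-3-methoxyphenyl]acetate
Conditions: BnBr (2.3 equiv), K2CO3 (2.5 equiv), DMF, 60 °C
Reagents that add atoms: benzyl bromide, BrCc1ccccc1
Why: Williamson etherification of the phenol and alkylation of the carboxylate in one operation; the ester group is reduced off in step 8, so its identity is immaterial.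

Step 6
Reactants: 9 benzyl 2-[4-(benzyloxy)-3-methoxyphenyl]acetate
Product: 11 benzyl 2-bromo-2-[4-(benzyloxy)-3-methoxyphenyl]acetate (racemic), via trimethylsilyl ketene acetal 10 (not isolated)
Conditions: Me3SiOTf (1.2 equiv), Et3N (1.5 equiv), CH2Cl2, 0 °C; then NBS (1.05 equiv), −78 to 0 °C
Reagents that add atoms: N-bromosuccinimide, O=C1CCC(=O)N1Br
Why: Soft enolisation of the acidic arylacetate to its silyl ketene acetal, then electrophilic α-bromination; the ionic path avoids radical bromination of the benzylic ether CH2 groups, and the new stereocentre is racemic.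

Step 7
Reactants: 7 6-(benzyloxy)-3-[2-(benzyloxy)benzyl]-2-hydroxy-4-methoxybenzaldehyde; 11 benzyl 2-bromo-2-[4-(benzyloxy)-3-methoxyphenyl]acetate
Product: 12 benzyl 2-{3-(benzyloxy)-6-[2-(benzyloxy)benzyl]-2-formyl-5-methoxyphenoxy}-2-[4-(benzyloxy)-3-methoxyphenyl]acetate (racemic)
Conditions: K2CO3 (1.5 equiv), DMF, 0 °C to rt
Reagents that add atoms: none
Why: Williamson O-alkylation (SN2) of the phenoxide by a highly reactive secondary benzylic α-bromo ester, forming the O1–C2 bond; a mild base at low temperature keeps the aldol of the product onto the ortho aldehyde slow, and C2 is formed racemic.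

Step 8
Reactants: 12 benzyl 2-{3-(benzyloxy)-6-[2-(benzyloxy)benzyl]-2-formyl-5-methoxyphenoxy}-2-[4-(benzyloxy)-3-methoxyphenyl]acetate
Product: 13 2-{3-(benzyloxy)-6-[2-(benzyloxy)benzyl]-2-(hydroxymethyl)-5-methoxyphenoxy}-2-[4-(benzyloxy)-3-methoxyphenyl]ethan-1-ol (racemic)
Conditions: LiAlH4 (2.2 equiv), THF, 0 °C; H2O, aq NaOH
Reagents that add atoms: none
Why: Hydride reduction of both the aryl aldehyde and the ester to primary alcohols; aryl ethers and the C2 stereocentre are untouched.

Step 9
Reactants: 13 2-{3-(benzyloxy)-6-[2-(benzyloxy)benzyl]-2-(hydroxymethyl)-5-methoxyphenoxy}-2-[4-(benzyloxy)-3-methoxyphenyl]ethan-1-ol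
Product: 14 6-(benzyloxy)-3-[2-(benzyloxy)benzyl]-2-{1-[4-(benzyloxy)-3-methoxyphenyl]-2-oxoethoxy}-4-methoxybenzaldehyde (racemic)
Conditions: Dess–Martin periodinane (2.5 equiv), pyridine (5 equiv), CH2Cl2, 0 °C to rt; used at once
Reagents that add atoms: none
Why: Dess–Martin oxidation of both primary alcohols under buffered conditions; it avoids a sulfonium leaving group on the trialkoxybenzyl carbon and the amine-mediated enolisation of the new α-aryloxy-α-aryl aldehyde that an activated-DMSO oxidation would risk.

Step 10
Reactants: 14 6-(benzyloxy)-3-[2-(benzyloxy)benzyl]-2-{1-[4-(benzyloxy)-3-methoxyphenyl]-2-oxoethoxy}-4-methoxybenzaldehyde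
Product: 15 rac-(2S,3R,4R)-5-(benzyloxy)-2-[4-(benzyloxy)-3-methoxyphenyl]-8-[2-(benzyloxy)benzyl]-7-methoxychromane-3,4-diol (2,3-trans-3,4-cis)
Conditions: SmI2 (2.5 equiv, 0.1 M in THF) added slowly to 14 (0.01 M), THF, −78 to −40 °C; aq NH4Cl
Reagents that add atoms: none
Why: Electron transfer from SmI2 (divalent samarium) to the ring A aldehyde, the conjugated and more easily reduced carbonyl, should give a samarium ketyl at C4 whose trivalent samarium also binds the side-chain carbonyl oxygen. The ketyl carbon adds to the side-chain aldehyde carbon in a 6-exo-trig closure that forms C3–C4 and ring C, while a second SmI2 supplies the second electron to give the samarium diolate, protonated on work-up. The closest known reaction type is the SmI2-mediated intramolecular pinacol coupling of 1,6-dialdehydes, α-oxygenated ones included, to cis-cyclohexane-1,2-diols. The 3,4-cis relation of the new stereocentres C3 and C4 is controlled by the samarium ion bridging both oxygens in the transition state. The 2,3-trans relation is controlled by the existing C2 centre, whose aryl group takes the pseudo-equatorial position of the chair-like transition state and turns the C3 oxygen to the opposite face. The step needs ketyl formation at the aryl aldehyde and ring closure faster than expulsion of the ring A aryloxide from a ketyl at C3; conjugation of the ring A aldehyde, −78 °C, no HMPA and slow addition of the reductant to dilute 14 serve this, although the three alkoxy donors on ring A narrow the gap between the two aldehydes. All three stereocentres are racemic and are erased in step 11, so any diastereomeric diol would be carried on as well.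

Step 11
Reactants: 15 rac-(2S,3R,4R)-5-(benzyloxy)-2-[4-(benzyloxy)-3-methoxyphenyl]-8-[2-(benzyloxy)benzyl]-7-methoxychromane-3,4-diol
Product: 18 5-(benzyloxy)-2-[4-(benzyloxy)-3-methoxyphenyl]-8-[2-(benzyloxy)benzyl]-3-hydroxy-7-methoxy-4H-chromen-4-one, via trans-3-hydroxyflavanone 16 (not isolated), via flavan-3,4-dione 17 (not isolated)
Conditions: IBX (3 equiv), DMSO, rt to 40 °C
Reagents that add atoms: none
Why: IBX oxidation of secondary alcohols, which takes 1,2-diols to 1,2-dicarbonyl compounds without glycol cleavage; the benzylic C4 carbinol should react first (16), then the α-hydroxy ketone (17), and the dione enolises through the acidic C2–H to the aromatic 3-hydroxychromen-4-one, erasing all three stereocentres.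

Step 12
Reactants: 18 5-(benzyloxy)-2-[4-(benzyloxy)-3-methoxyphenyl]-8-[2-(benzyloxy)benzyl]-3-hydroxy-7-methoxy-4H-chromen-4-one
Product: 19 5-(benzyloxy)-2-[4-(benzyloxy)-3-methoxyphenyl]-8-[2-(benzyloxy)benzyl]-3,7-dimethoxy-4H-chromen-4-one
Conditions: MeI (1.5 equiv), K2CO3 (2 equiv), acetone, 50 °C
Reagents that add atoms: iodomethane, CI
Why: Williamson O-methylation of the flavonol enol, the only acidic hydroxyl in 18 because O5 is benzylated; carbonate in acetone favours O- over C-alkylation.

Step 13
Reactants: 19 5-(benzyloxy)-2-[4-(benzyloxy)-3-methoxyphenyl]-8-[2-(benzyloxy)benzyl]-3,7-dimethoxy-4H-chromen-4-one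
Product: 20 5-hydroxy-2-(4-hydroxy-3-methoxyphenyl)-8-(2-hydroxybenzyl)-3,7-dimethoxy-4H-chromen-4-one
Conditions: H2 (1 atm), 10% Pd/C, THF–MeOH, rt
Reagents that add atoms: none
Why: Catalytic hydrogenolysis of the three aryl benzyl ethers; the tetrasubstituted vinylogous-ester C2=C3 bond, the diarylmethane and the methyl ethers should be inert at 1 atm and rt, so only O5, O4′ and O2″ are uncovered.

Compound list

1 | 2,4-dihydroxy-6-methoxybenzaldehyde | COc1cc(O)cc(O)c1C=O | starting material
2 | 4-(benzyloxy)-2-hydroxy-6-methoxybenzaldehyde | COc1cc(OCc2ccccc2)cc(O)c1C=O | intermediate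
3 | benzyl 2-bromophenyl ether | Brc1ccccc1OCc1ccccc1 | starting material
4 | 2-(benzyloxy)phenylmagnesium bromide (not isolated) | Br[Mg]c1ccccc1OCc1ccccc1 | intermediate
5 | 5-(benzyloxy)-2-{[2-(benzyloxy)phenyl](hydroxy)methyl}-3-methoxyphenol (racemic, one enantiomer drawn) | COc1cc(OCc2ccccc2)cc(O)c1[C@H](O)c1ccccc1OCc1ccccc1 | intermediate
6 | 5-(benzyloxy)-2-[2-(benzyloxy)benzyl]-3-methoxyphenol | COc1cc(OCc2ccccc2)cc(O)c1Cc1ccccc1OCc1ccccc1 | intermediate
7 | 6-(benzyloxy)-3-[2-(benzyloxy)benzyl]-2-hydroxy-4-methoxybenzaldehyde | COc1cc(OCc2ccccc2)c(C=O)c(O)c1Cc1ccccc1OCc1ccccc1 | intermediate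
8 | homovanillic acid | COc1cc(CC(=O)O)ccc1O | starting material
9 | benzyl 2-[4-(benzyloxy)-3-methoxyphenyl]acetate | COc1cc(CC(=O)OCc2ccccc2)ccc1OCc1ccccc1 | intermediate
10 | {1-(benzyloxy)-2-[4-(benzyloxy)-3-methoxyphenyl]ethenyloxy}trimethylsilane (not isolated; mixture of double-bond isomers, geometry of no consequence) | COc1cc(C=C(OCc2ccccc2)O[Si](C)(C)C)ccc1OCc1ccccc1 | intermediate
11 | benzyl 2-bromo-2-[4-(benzyloxy)-3-methoxyphenyl]acetate (racemic, one enantiomer drawn) | COc1cc([C@@H](Br)C(=O)OCc2ccccc2)ccc1OCc1ccccc1 | intermediate
12 | benzyl 2-{3-(benzyloxy)-6-[2-(benzyloxy)benzyl]-2-formyl-5-methoxyphenoxy}-2-[4-(benzyloxy)-3-methoxyphenyl]acetate (racemic, one enantiomer drawn) | O=Cc1c(OCc2ccccc2)cc(OC)c(Cc2ccccc2OCc2ccccc2)c1O[C@H](C(=O)OCc1ccccc1)c1ccc(OCc2ccccc2)c(OC)c1 | intermediate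
13 | 2-{3-(benzyloxy)-6-[2-(benzyloxy)benzyl]-2-(hydroxymethyl)-5-methoxyphenoxy}-2-[4-(benzyloxy)-3-methoxyphenyl]ethan-1-ol (racemic, one enantiomer drawn) | OCc1c(OCc2ccccc2)cc(OC)c(Cc2ccccc2OCc2ccccc2)c1O[C@H](CO)c1ccc(OCc2ccccc2)c(OC)c1 | intermediate
14 | 6-(benzyloxy)-3-[2-(benzyloxy)benzyl]-2-{1-[4-(benzyloxy)-3-methoxyphenyl]-2-oxoethoxy}-4-methoxybenzaldehyde (racemic, one enantiomer drawn) | O=Cc1c(OCc2ccccc2)cc(OC)c(Cc2ccccc2OCc2ccccc2)c1O[C@H](C=O)c1ccc(OCc2ccccc2)c(OC)c1 | intermediate
15 | rac-(2S,3R,4R)-5-(benzyloxy)-2-[4-(benzyloxy)-3-methoxyphenyl]-8-[2-(benzyloxy)benzyl]-7-methoxychromane-3,4-diol (2,3-trans-3,4-cis, one enantiomer drawn) | O[C@H]1[C@@H](O)[C@H](c2ccc(OCc3ccccc3)c(OC)c2)Oc2c1c(OCc1ccccc1)cc(OC)c2Cc1ccccc1OCc1ccccc1 | intermediate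
16 | rac-(2S,3S)-5-(benzyloxy)-2-[4-(benzyloxy)-3-methoxyphenyl]-8-[2-(benzyloxy)benzyl]-3-hydroxy-7-methoxychroman-4-one (2,3-trans, not isolated, one enantiomer drawn) | O=C1[C@@H](O)[C@H](c2ccc(OCc3ccccc3)c(OC)c2)Oc2c1c(OCc1ccccc1)cc(OC)c2Cc1ccccc1OCc1ccccc1 | intermediate
17 | rac-(2S)-5-(benzyloxy)-2-[4-(benzyloxy)-3-methoxyphenyl]-8-[2-(benzyloxy)benzyl]-7-methoxychromane-3,4-dione (not isolated, one enantiomer drawn) | O=C1C(=O)[C@H](c2ccc(OCc3ccccc3)c(OC)c2)Oc2c1c(OCc1ccccc1)cc(OC)c2Cc1ccccc1OCc1ccccc1 | intermediate
18 | 5-(benzyloxy)-2-[4-(benzyloxy)-3-methoxyphenyl]-8-[2-(benzyloxy)benzyl]-3-hydroxy-7-methoxy-4H-chromen-4-one | O=c1c(O)c(-c2ccc(OCc3ccccc3)c(OC)c2)oc2c(Cc3ccccc3OCc3ccccc3)c(OC)cc(OCc3ccccc3)c12 | intermediate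
19 | 5-(benzyloxy)-2-[4-(benzyloxy)-3-methoxyphenyl]-8-[2-(benzyloxy)benzyl]-3,7-dimethoxy-4H-chromen-4-one | COc1c(-c2ccc(OCc3ccccc3)c(OC)c2)oc2c(Cc3ccccc3OCc3ccccc3)c(OC)cc(OCc3ccccc3)c2c1=O | intermediate
20 | 5-hydroxy-2-(4-hydroxy-3-methoxyphenyl)-8-(2-hydroxybenzyl)-3,7-dimethoxy-4H-chromen-4-one | COc1cc(-c2oc3c(Cc4ccccc4O)c(OC)cc(O)c3c(=O)c2OC)ccc1O | target

Total step count: 13. Longest linear sequence: 11 steps (steps 1 to 4, then 7 to 13).

Least certain steps

Step 10 (key step). The most likely failure is fragmentation instead of cyclisation. If an electron enters the side-chain aldehyde, the ketyl at C3 can expel the ring A aryloxide from C2, and the three alkoxy donors make the ring A aldehyde harder to reduce than a plain benzaldehyde. Simple reduction of either aldehyde to the alcohol is the second risk, and 14 itself may aldolise if stored.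

The fallback makes the C3–C4 bond as an alkene without any one-electron step and adds the two oxygens afterwards. It sets out from 14 and returns at 15. Double Wittig methylenation of 14 (Ph3P=CH2 from methyltriphenylphosphonium bromide and KN(SiMe3)2, THF, −78 to 0 °C) would give 1-(benzyloxy)-4-[2-(benzyloxy)benzyl]-3-({1-[4-(benzyloxy)-3-methoxyphenyl]prop-2-en-1-yl}oxy)-5-methoxy-2-vinylbenzene F1. Ring-closing metathesis with the second-generation Grubbs catalyst (CH2Cl2, 40 °C) would close ring C as 5-(benzyloxy)-2-[4-(benzyloxy)-3-methoxyphenyl]-8-[2-(benzyloxy)benzyl]-7-methoxy-2H-chromene F2. Dihydroxylation with OsO4 (cat.) and N-methylmorpholine N-oxide in acetone–water, on the face opposite the C2 aryl group, would give the 2,3-trans-3,4-cis diol 15.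

Step 3. The diarylmethyl cation may be captured by a second electron-rich ring A (Friedel–Crafts oligomerisation) faster than by the silane, and the acid may begin to cleave or migrate the benzyl group on the phloroglucinol-type ring.

The fallback reaches the same ortho-benzyl phenol under anionic conditions through an ortho-quinone methide. It sets out from 2 and returns at 6, bypassing steps 2 and 3. Acylation of 2 with Boc2O (i-Pr2NEt, DMAP cat., CH2Cl2) would give tert-butyl [5-(benzyloxy)-2-formyl-3-methoxyphenyl] carbonate F3. Addition of 4 (1.1 equiv, THF, −78 °C) gives an alkoxide that takes over the carbonate group; on warming, the phenoxide expels tert-butyl carbonate to form 3-(benzyloxy)-6-{[2-(benzyloxy)phenyl]methylidene}-5-methoxycyclohexa-2,4-dien-1-one F4. This transient is reduced in the same flask by NaBH4 to 6.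

Step 7. The hindered, chelated phenoxide may react slowly, so that elimination or hydrolysis of 11 competes. The product has an acidic C2–H and may close a five-membered ring by aldol addition onto the ortho aldehyde under the basic conditions.

The fallback forms the O1–C2 bond by carbenoid O–H insertion under neutral conditions. It sets out from 9 (with 7) and returns at 12. Diazo transfer to 9 (4-acetamidobenzenesulfonyl azide, DBU, MeCN) would give benzyl 2-diazo-2-[4-(benzyloxy)-3-methoxyphenyl]acetate F5. Slow addition of F5 to 7 with Rh2(OAc)4 (1 mol %) in CH2Cl2 would insert the carbenoid into the phenolic O–H and give 12.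

Step 11. Over-oxidation is the main risk: glycol cleavage of the cis-diol, oxidation of the doubly benzylic CH2 bridge, or further oxidation of the electron-rich flavonol once formed. Ionisation of the C4 carbinol by the acidic reagent is a second risk.

The fallback separates the two oxidations and uses a different mechanism for each. It sets out from 15 and returns at 18. Activated MnO2 (CH2Cl2, rt) oxidises only the benzylic C4 carbinol and gives 16, which is isolated. Dehydrogenation through the C3 enol with I2 and KOAc in AcOH (100 °C), the classical dihydroflavonol-to-flavonol conversion, then gives 18. This fallback makes no compound outside the list (F0).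

Further compounds

F1 | step 10 | 1-(benzyloxy)-4-[2-(benzyloxy)benzyl]-3-({1-[4-(benzyloxy)-3-methoxyphenyl]prop-2-en-1-yl}oxy)-5-methoxy-2-vinylbenzene (racemic, one enantiomer drawn) | C=Cc1c(OCc2ccccc2)cc(OC)c(Cc2ccccc2OCc2ccccc2)c1O[C@H](C=C)c1ccc(OCc2ccccc2)c(OC)c1
F2 | step 10 | 5-(benzyloxy)-2-[4-(benzyloxy)-3-methoxyphenyl]-8-[2-(benzyloxy)benzyl]-7-methoxy-2H-chromene (racemic, one enantiomer drawn) | COc1cc(OCc2ccccc2)c2C=C[C@H](c3ccc(OCc4ccccc4)c(OC)c3)Oc2c1Cc1ccccc1OCc1ccccc1
F3 | step 3 | tert-butyl [5-(benzyloxy)-2-formyl-3-methoxyphenyl] carbonate | COc1cc(OCc2ccccc2)cc(OC(=O)OC(C)(C)C)c1C=O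
F4 | step 3 | 3-(benzyloxy)-6-{[2-(benzyloxy)phenyl]methylidene}-5-methoxycyclohexa-2,4-dien-1-one (transient, exocyclic geometry not defined) | O=C1C=C(OCc2ccccc2)C=C(OC)C1=Cc1ccccc1OCc1ccccc1
F5 | step 7 | benzyl 2-diazo-2-[4-(benzyloxy)-3-methoxyphenyl]acetate | COc1cc(C(=[N+]=[N-])C(=O)OCc2ccccc2)ccc1OCc1ccccc1
F0 | step 11 | none | none
A1 | alternative 1 | 5-hydroxy-2-(4-isopropoxy-3-methoxyphenyl)-8-(2-isopropoxybenzyl)-3,7-dimethoxy-4H-chromen-4-one | COc1cc(-c2oc3c(Cc4ccccc4OC(C)C)c(OC)cc(O)c3c(=O)c2OC)ccc1OC(C)C
A2 | alternative 2 | 2-(4-benzyloxy-3-methoxyphenyl)-8-(2-benzyloxybenzyl)-5-hydroxy-3,7-dimethoxy-4H-chromen-4-one | COc1cc(-c2oc3c(Cc4ccccc4OCc4ccccc4)c(OC)cc(O)c3c(=O)c2OC)ccc1OCc1ccccc1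
A3 | alternative 2 | methoxyacetylene | COC#C
A4 | alternative 3 | 2-(4-benzyloxy-3-methoxyphenyl)-8-(2-benzyloxybenzyl)-3,5,7-trimethoxy-4H-chromen-4-one | COc1cc(-c2oc3c(Cc4ccccc4OCc4ccccc4)c(OC)cc(OC)c3c(=O)c2OC)ccc1OCc1ccccc1
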